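**Retrosynthetic overview**
- Target ⇒ E-stilbene C=C by Horner–Wadsworth–Emmons olefination of a ring B benzodioxane carbaldehyde with a silylated 3,5-dihydroxybenzylphosphonate (ring D).
- Benzodioxane ⇒ open 8'-O-aryl ether carbinol by disconnecting the O–C7' bond of dioxane ring C. The strategy rests on C7', the benzylic dioxane carbon bearing ring A: the free para-hydroxyl of ring A makes the C7'–O bond reversible through the ring A para-quinone methide, so trans-2,3-disubstituted ring C is the thermodynamic sink and C7' needs no earlier control.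
- Carbinol ⇒ C7'–C8' bond from a ring A aryl Grignard reagent and a lactol in which the ring B phenol is masked as the hemiacetal oxygen.
- Lactol ⇒ C8'–O(aryl) bond by Mitsunobu inversion of an (S)-glycerate-derived hydroxy ester with 3,4-dihydroxybenzaldehyde; C8' is the only stereocentre brought in.
- Rings A, B and D are bought; ring C is the only ring formed (in the key step).

Key step: step 8

Remark on labels and abbreviations: C7' is the dioxane carbon bearing ring A (4-hydroxy-3,5-dimethoxyphenyl), C8' the dioxane carbon bearing C9' (the CH2OH carbon), ring B the benzo ring, ring C the dioxane, ring D the resorcinol ring; TBDPS = tert-butyldiphenylsilyl, TBS = tert-butyldimethylsilyl, THP = tetrahydropyran-2-yl.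

**Route**

Step 1
Reactants: 1 methyl (4S)-2,2-dimethyl-1,3-dioxolane-4-carboxylate
Product: 2 methyl (2S)-2,3-dihydroxypropanoate
Conditions: AcOH/H2O (4:1), 45 °C; toluene azeotrope
Reagents that add atoms: none
Why: Acid-catalysed acetonide hydrolysis (acetal cleavage) should free the diol without touching the ester or the stereocentre, which is carried over as (S).

Step 2
Reactants: 2 methyl (2S)-2,3-dihydroxypropanoate
Product: 3 methyl (2S)-3-[(tert-butyldiphenylsilyl)oxy]-2-hydroxypropanoate
Conditions: TBDPSCl (1.05 equiv), imidazole, CH2Cl2, 0 °C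
Reagents that add atoms: tert-butyl(chloro)diphenylsilane, CC(C)(C)[Si](Cl)(c1ccccc1)c1ccccc1
Why: Silyl ether formation with the bulky chlorosilane is selective for the primary hydroxyl, leaving the secondary hydroxyl free for step 3 and the stereocentre untouched.

Step 3
Reactants: 3 methyl (2S)-3-[(tert-butyldiphenylsilyl)oxy]-2-hydroxypropanoate; 4 3,4-dihydroxybenzaldehyde
Product: 5 methyl (2R)-3-[(tert-butyldiphenylsilyl)oxy]-2-(4-formyl-2-hydroxyphenoxy)propanoate
Conditions: PPh3, DIAD, THF, 0 °C → rt (4 in 1.5-fold excess)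
Reagents that add atoms: none
Why: Mitsunobu etherification, in which the phenoxide displaces the secondary oxyphosphonium by SN2 with inversion and so sets C8' as (R); the 4-hydroxyl, para to the formyl group and by far the more acidic phenol, should be the one ionized and alkylated, and the excess of 4 suppresses bis-alkylation.

Step 4
Reactants: 5 methyl (2R)-3-[(tert-butyldiphenylsilyl)oxy]-2-(4-formyl-2-hydroxyphenoxy)propanoate
Product: 7 (3R)-3-[[(tert-butyldiphenylsilyl)oxy]methyl]-7-(1,3-dioxolan-2-yl)-1,4-benzodioxin-2(3H)-one, via dioxolane ester 6 (not isolated)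
Conditions: ethylene glycol (1.2 equiv), TsOH·H2O (cat.), toluene, reflux, Dean–Stark trap
Reagents that add atoms: ethylene glycol, OCCO
Why: Acid-catalysed acetalization of the aldehyde followed by intramolecular transesterification of the ortho-phenol onto the ester (lactonization of a 2-hydroxyphenoxyacetate to the six-membered 1,4-benzodioxin-2-one), both driven by azeotropic removal of water and methanol, should mask the aldehyde and the ring B phenol in one operation without breaking a bond at C8'.

Step 5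
Reactants: 7 (3R)-3-[[(tert-butyldiphenylsilyl)oxy]methyl]-7-(1,3-dioxolan-2-yl)-1,4-benzodioxin-2(3H)-one
Product: 8 (3R)-3-[[(tert-butyldiphenylsilyl)oxy]methyl]-7-(1,3-dioxolan-2-yl)-2,3-dihydro-1,4-benzodioxin-2-ol (both C2 epimers)
Conditions: i-Bu2AlH (1.1 equiv), CH2Cl2, −78 °C; aq. KNaC4H4O6
Reagents that add atoms: none
Why: Partial reduction of a lactone to the lactol by i-Bu2AlH at −78 °C, where the tetrahedral aluminium alkoxide survives until work-up as is routine for dihydrocoumarin-type aryl lactones; the hemiacetal carbon forms as an inconsequential epimer mixture and C8' is untouched.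

Step 6
Reactants: 9 4-bromo-2,6-dimethoxyphenol
Product: 10 2-(4-bromo-2,6-dimethoxyphenoxy)tetrahydro-2H-pyran (racemic THP ether)
Conditions: 3,4-dihydro-2H-pyran, PPTS (cat.), CH2Cl2, rt
Reagents that add atoms: 3,4-dihydro-2H-pyran, C1=COCCC1
Why: Acid-catalysed addition of the phenol to the enol ether (tetrahydropyranyl ether formation) gives a base-stable, acid-labile mask for the ring A phenol that tolerates Grignard formation.

Step 7
Reactants: 8 (3R)-3-[[(tert-butyldiphenylsilyl)oxy]methyl]-7-(1,3-dioxolan-2-yl)-2,3-dihydro-1,4-benzodioxin-2-ol; 10 2-(4-bromo-2,6-dimethoxyphenoxy)tetrahydro-2H-pyran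
Product: 13 (1RS,2R)-3-[(tert-butyldiphenylsilyl)oxy]-1-[3,5-dimethoxy-4-(THP-oxy)phenyl]-2-[4-(1,3-dioxolan-2-yl)-2-hydroxyphenoxy]propan-1-ol (both C7' epimers; protected precursor of the key step), via arylmagnesium bromide 11 (not isolated), via ring-opened aldehyde 12 (not isolated)
Conditions: 10, Mg, I2 (cat.), THF, 50 °C; then 8, THF, 0 °C → rt (3 equiv of 11); aq. NH4Cl
Reagents that add atoms: none
Why: Grignard addition to a lactol, in which one equivalent of 11 deprotonates the hemiacetal, the magnesium salt opens to the phenoxide aldehyde 12 and a second equivalent adds to the formyl carbon to form the C7'–C8' bond; both C7' epimers are expected and both are usable because step 8 is stereoconvergent, while C8' should be kept because the aldehyde is trapped faster than it enolizes.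

Step 8
Reactants: 13 (1RS,2R)-3-[(tert-butyldiphenylsilyl)oxy]-1-[3,5-dimethoxy-4-(THP-oxy)phenyl]-2-[4-(1,3-dioxolan-2-yl)-2-hydroxyphenoxy]propan-1-ol
Product: 16 (2R,3R)-2-[[(tert-butyldiphenylsilyl)oxy]methyl]-3-(4-hydroxy-3,5-dimethoxyphenyl)-2,3-dihydro-1,4-benzodioxine-6-carbaldehyde, via phenol aldehyde carbinol 14 (not isolated), via quinone methide 15 (not isolated)
Conditions: TsOH·H2O (0.5 equiv), MeCN/H2O (20:1), 0.01 M, rt → 45 °C
Reagents that add atoms: water, O
Why: Aqueous acid should first hydrolyse the aryl THP ether and the dioxolane (13 → 14) and then protonate the C7' hydroxyl, and loss of water gives the benzylic cation that is the O-protonated para-quinone methide 15 of ring A. The ring B hydroxyl ortho to the C8' ether oxygen adds to C7' of 15 in a 6-exo-trig oxa-1,6-addition that forms the O–C7' bond and closes dioxane ring C; the closest known reaction type is the acid-mediated cyclization of ortho-hydroxyaryl β-aryl ether carbinols (lignin β-O-4 models, flavonolignan intermediates) to 2-aryl-1,4-benzodioxanes. The new C7' stereocentre is controlled by the fixed (R)-C8' centre, because a chair-like closure places ring A and the CH2OSi group both equatorial and because the benzylic C7'–O bond re-ionizes under the same acid, so both carbinol epimers and any cis product should drain to the trans (2R,3R) isomer. C8' takes no part in the cation and keeps its configuration, and proton loss from C8' would lead to an enol ether that cannot return to 15, which would cost material but not enantiopurity. The step needs O- over C-attack and intra- over intermolecular capture, which the formyl-deactivated ring B, the six-membered intramolecular closure and high dilution should secure; the silyl ether on O9' also blocks loss of C9' as formaldehyde.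

Step 9
Reactants: 16 (2R,3R)-2-[[(tert-butyldiphenylsilyl)oxy]methyl]-3-(4-hydroxy-3,5-dimethoxyphenyl)-2,3-dihydro-1,4-benzodioxine-6-carbaldehyde
Product: 17 (2R,3R)-3-[4-[(tert-butyldimethylsilyl)oxy]-3,5-dimethoxyphenyl]-2-[[(tert-butyldiphenylsilyl)oxy]methyl]-2,3-dihydro-1,4-benzodioxine-6-carbaldehyde
Conditions: TBSCl, imidazole, DMF, rt
Reagents that add atoms: tert-butyl(chloro)dimethylsilane, CC(C)(C)[Si](C)(C)Cl
Why: Silyl ether formation on the ring A phenol removes the acidic proton, so that under the basic conditions of step 14 no phenoxide can reopen the C7'–O bond through the quinone methide.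

Step 10
Reactants: 18 3,5-dihydroxybenzyl alcohol
Product: 19 tert-butyl[[3,5-bis[(tert-butyldimethylsilyl)oxy]phenyl]methoxy]dimethylsilane
Conditions: TBSCl (3.5 equiv), imidazole, DMF, rt
Reagents that add atoms: tert-butyl(chloro)dimethylsilane, CC(C)(C)[Si](C)(C)Cl
Why: Exhaustive silyl ether formation on both phenols and the benzylic alcohol under standard chlorosilane/imidazole conditions.

Step 11
Reactants: 19 tert-butyl[[3,5-bis[(tert-butyldimethylsilyl)oxy]phenyl]methoxy]dimethylsilane
Product: 20 [3,5-bis[(tert-butyldimethylsilyl)oxy]phenyl]methanol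
Conditions: AcOH/THF/H2O (3:1:1), rt
Reagents that add atoms: none
Why: Selective acidic hydrolysis of the alkyl silyl ether, since aryl TBS ethers are far more resistant to mild acid than a primary benzylic TBS ether.

Step 12
Reactants: 20 [3,5-bis[(tert-butyldimethylsilyl)oxy]phenyl]methanol
Product: 21 [[5-(bromomethyl)-1,3-phenylene]bis(oxy)]bis(tert-butyldimethylsilane)
Conditions: CBr4, PPh3, CH2Cl2, 0 °C
Reagents that add atoms: carbon tetrabromide, BrC(Br)(Br)Br
Why: Appel bromination converts the benzylic alcohol into the bromide under neutral conditions that leave the aryl silyl ethers intact.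

Step 13
Reactants: 21 [[5-(bromomethyl)-1,3-phenylene]bis(oxy)]bis(tert-butyldimethylsilane)
Product: 22 diethyl [3,5-bis[(tert-butyldimethylsilyl)oxy]benzyl]phosphonate
Conditions: P(OEt)3 (neat), 130 °C
Reagents that add atoms: triethyl phosphite, CCOP(OCC)OCC
Why: Michaelis–Arbuzov reaction of the benzylic bromide with triethyl phosphite gives the phosphonate with loss of bromoethane.

Step 14
Reactants: 17 (2R,3R)-3-[4-[(tert-butyldimethylsilyl)oxy]-3,5-dimethoxyphenyl]-2-[[(tert-butyldiphenylsilyl)oxy]methyl]-2,3-dihydro-1,4-benzodioxine-6-carbaldehyde; 22 diethyl [3,5-bis[(tert-butyldimethylsilyl)oxy]benzyl]phosphonate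
Product: 23 tetrasilyl derivative of the target: the (E)-stilbene from 17 and 22, with TBS on the ring A phenol and on both ring D phenols and TBDPS on O9', (2R,3R)
Conditions: NaH, THF, 0 °C → rt
Reagents that add atoms: none
Why: Horner–Wadsworth–Emmons olefination of the aryl aldehyde with the semi-stabilized benzylphosphonate anion, which should give the E-stilbene through the reversible addition typical of such phosphonates; no stereocentre is affected.

Step 15
Reactants: 23 tetrasilyl derivative of the target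
Product: 24 5-[(E)-2-[(2R,3R)-3-(4-hydroxy-3,5-dimethoxyphenyl)-2-(hydroxymethyl)-2,3-dihydro-1,4-benzodioxin-6-yl]ethenyl]benzene-1,3-diol
Conditions: Bu4NF, AcOH (1:1, excess), THF, 0 °C → rt
Reagents that add atoms: none
Why: Fluoride-induced cleavage of the three aryl TBS ethers and the primary TBDPS ether; the acetic acid buffer keeps the ring A phenol protonated so that the C7'–O bond is not opened via the phenoxide, and reclosure would in any case return the trans isomer.

**Compound list**

1 | methyl (4S)-2,2-dimethyl-1,3-dioxolane-4-carboxylate | COC(=O)[C@@H]1COC(C)(C)O1 | starting material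
2 | methyl (2S)-2,3-dihydroxypropanoate | COC(=O)[C@@H](O)CO | intermediate
3 | methyl (2S)-3-[(tert-butyldiphenylsilyl)oxy]-2-hydroxypropanoate | COC(=O)[C@@H](O)CO[Si](c1ccccc1)(c1ccccc1)C(C)(C)C | intermediate
4 | 3,4-dihydroxybenzaldehyde | O=Cc1ccc(O)c(O)c1 | starting material
5 | methyl (2R)-3-[(tert-butyldiphenylsilyl)oxy]-2-(4-formyl-2-hydroxyphenoxy)propanoate | COC(=O)[C@H](Oc1ccc(C=O)cc1O)CO[Si](c1ccccc1)(c1ccccc1)C(C)(C)C | intermediate
6 | methyl (2R)-3-[(tert-butyldiphenylsilyl)oxy]-2-[4-(1,3-dioxolan-2-yl)-2-hydroxyphenoxy]propanoate (not isolated) | COC(=O)[C@H](Oc1ccc(C2OCCO2)cc1O)CO[Si](c1ccccc1)(c1ccccc1)C(C)(C)C | intermediate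
7 | (3R)-3-[[(tert-butyldiphenylsilyl)oxy]methyl]-7-(1,3-dioxolan-2-yl)-1,4-benzodioxin-2(3H)-one | O=C1Oc2cc(C3OCCO3)ccc2O[C@@H]1CO[Si](c1ccccc1)(c1ccccc1)C(C)(C)C | intermediate
8 | (3R)-3-[[(tert-butyldiphenylsilyl)oxy]methyl]-7-(1,3-dioxolan-2-yl)-2,3-dihydro-1,4-benzodioxin-2-ol, both C2 epimers | OC1Oc2cc(C3OCCO3)ccc2O[C@@H]1CO[Si](c1ccccc1)(c1ccccc1)C(C)(C)C | intermediate
9 | 4-bromo-2,6-dimethoxyphenol | COc1cc(Br)cc(OC)c1O | starting material
10 | 2-(4-bromo-2,6-dimethoxyphenoxy)tetrahydro-2H-pyran, racemic | COc1cc(Br)cc(OC)c1OC1CCCCO1 | intermediate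
11 | [3,5-dimethoxy-4-(tetrahydro-2H-pyran-2-yloxy)phenyl]magnesium bromide (not isolated) | COc1cc([Mg]Br)cc(OC)c1OC1CCCCO1 | intermediate
12 | (2R)-3-[(tert-butyldiphenylsilyl)oxy]-2-[4-(1,3-dioxolan-2-yl)-2-hydroxyphenoxy]propanal, present in the flask as its magnesium phenoxide (not isolated) | O=C[C@H](Oc1ccc(C2OCCO2)cc1O)CO[Si](c1ccccc1)(c1ccccc1)C(C)(C)C | intermediate
13 | (1RS,2R)-3-[(tert-butyldiphenylsilyl)oxy]-1-[3,5-dimethoxy-4-(tetrahydro-2H-pyran-2-yloxy)phenyl]-2-[4-(1,3-dioxolan-2-yl)-2-hydroxyphenoxy]propan-1-ol, mixture at C7' and at the THP carbon | COc1cc(C(O)[C@@H](CO[Si](c2ccccc2)(c2ccccc2)C(C)(C)C)Oc2ccc(C3OCCO3)cc2O)cc(OC)c1OC1CCCCO1 | intermediate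
14 | 4-[[(1RS,2R)-3-[(tert-butyldiphenylsilyl)oxy]-1-hydroxy-1-(4-hydroxy-3,5-dimethoxyphenyl)propan-2-yl]oxy]-3-hydroxybenzaldehyde, both C7' epimers (not isolated) | COc1cc(C(O)[C@@H](CO[Si](c2ccccc2)(c2ccccc2)C(C)(C)C)Oc2ccc(C=O)cc2O)cc(OC)c1O | intermediate
15 | ring A para-quinone methide, 4-[3-[(tert-butyldiphenylsilyl)oxy]-2-(4-formyl-2-hydroxyphenoxy)propylidene]-2,6-dimethoxycyclohexa-2,5-dien-1-one, C8' arranged as in 14 (descriptor S only through a priority change) (not isolated) | COC1=CC(=C[C@@H](CO[Si](c2ccccc2)(c2ccccc2)C(C)(C)C)Oc2ccc(C=O)cc2O)C=C(OC)C1=O | intermediate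
16 | (2R,3R)-2-[[(tert-butyldiphenylsilyl)oxy]methyl]-3-(4-hydroxy-3,5-dimethoxyphenyl)-2,3-dihydro-1,4-benzodioxine-6-carbaldehyde, trans | COc1cc([C@H]2Oc3cc(C=O)ccc3O[C@@H]2CO[Si](c2ccccc2)(c2ccccc2)C(C)(C)C)cc(OC)c1O | intermediate
17 | (2R,3R)-3-[4-[(tert-butyldimethylsilyl)oxy]-3,5-dimethoxyphenyl]-2-[[(tert-butyldiphenylsilyl)oxy]methyl]-2,3-dihydro-1,4-benzodioxine-6-carbaldehyde | COc1cc([C@H]2Oc3cc(C=O)ccc3O[C@@H]2CO[Si](c2ccccc2)(c2ccccc2)C(C)(C)C)cc(OC)c1O[Si](C)(C)C(C)(C)C | intermediate
18 | 3,5-dihydroxybenzyl alcohol | OCc1cc(O)cc(O)c1 | starting material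
19 | tert-butyl[[3,5-bis[(tert-butyldimethylsilyl)oxy]phenyl]methoxy]dimethylsilane | CC(C)(C)[Si](C)(C)OCc1cc(O[Si](C)(C)C(C)(C)C)cc(O[Si](C)(C)C(C)(C)C)c1 | intermediate
20 | [3,5-bis[(tert-butyldimethylsilyl)oxy]phenyl]methanol | OCc1cc(O[Si](C)(C)C(C)(C)C)cc(O[Si](C)(C)C(C)(C)C)c1 | intermediate
21 | [[5-(bromomethyl)-1,3-phenylene]bis(oxy)]bis(tert-butyldimethylsilane) | BrCc1cc(O[Si](C)(C)C(C)(C)C)cc(O[Si](C)(C)C(C)(C)C)c1 | intermediate
22 | diethyl [3,5-bis[(tert-butyldimethylsilyl)oxy]benzyl]phosphonate | CCOP(=O)(Cc1cc(O[Si](C)(C)C(C)(C)C)cc(O[Si](C)(C)C(C)(C)C)c1)OCC | intermediate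
23 | tetrasilyl derivative of the target, (2R,3R), E-alkene; TBS on the ring A phenol and both ring D phenols, TBDPS on O9' | COc1cc([C@H]2Oc3cc(/C=C/c4cc(O[Si](C)(C)C(C)(C)C)cc(O[Si](C)(C)C(C)(C)C)c4)ccc3O[C@@H]2CO[Si](c2ccccc2)(c2ccccc2)C(C)(C)C)cc(OC)c1O[Si](C)(C)C(C)(C)C | intermediate
24 | 5-[(E)-2-[(2R,3R)-3-(4-hydroxy-3,5-dimethoxyphenyl)-2-(hydroxymethyl)-2,3-dihydro-1,4-benzodioxin-6-yl]ethenyl]benzene-1,3-diol | COc1cc([C@H]2Oc3cc(/C=C/c4cc(O)cc(O)c4)ccc3O[C@@H]2CO)cc(OC)c1O | target

**Step count**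

Total: 15 steps. Longest linear sequence: 10 steps (1, 2, 3, 4, 5, 7, 8, 9, 14, 15).

**Steps most likely to fail**

1. Step 8. At the acidity needed to unmask the phenol and the aldehyde, the benzylic cation may lose the C8' proton (enol ether formation and loss of the aryl ether) faster than it closes, or closure may stall at a cis/trans mixture.
Fallback (anionic quinone methide generation, no cation): it sets out from lactol 8 and returns at 16. Phenol 9 is silylated (TBSCl, imidazole, DMF) to tert-butyl(4-bromo-2,6-dimethoxyphenoxy)dimethylsilane F1. F1 is converted with Mg in THF into [4-[(tert-butyldimethylsilyl)oxy]-3,5-dimethoxyphenyl]magnesium bromide F2, which is added to 8 as in step 7 to give the ring A silyl-protected carbinol F3 as a C7' epimer mixture. Ac2O, pyridine and DMAP (cat.) acetylate the C7' hydroxyl and the ring B phenol to give the diacetate F4. Bu4NF in THF at 0 °C cleaves the aryl silyl ether, and the ring A phenoxide expels the C7' acetate by 1,6-elimination to give the quinone methide. K2CO3 in MeOH then frees the ring B phenoxide, which closes ring C and equilibrates through phenoxide-driven reopening to the trans benzodioxane acetal, 4-[(2R,3R)-2-[[(tert-butyldiphenylsilyl)oxy]methyl]-6-(1,3-dioxolan-2-yl)-2,3-dihydro-1,4-benzodioxin-3-yl]-2,6-dimethoxyphenol F5. PPTS in THF/H2O at 40 °C removes the dioxolane to give 16.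

2. Step 3. The two phenols may be differentiated poorly (alkylation at the 3-hydroxyl or at both), or the catechol may tie up the phosphonium reagent as a cyclic phosphorane.
Fallback (SN2 on a sulfonate with the mono-phenoxide): it sets out from 3 and returns at 5. Tf2O and 2,6-lutidine in CH2Cl2 at −78 °C convert 3, with retention, into methyl (2S)-3-[(tert-butyldiphenylsilyl)oxy]-2-[(trifluoromethanesulfonyl)oxy]propanoate F6. Aldehyde 4 with one equivalent of K2CO3 in MeCN at −20 °C is ionized only at the 4-hydroxyl, the basis of the established 4-O-selective alkylation of this aldehyde. This phenoxide displaces the triflate with inversion to give 5.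

3. Step 7. The basic reagent may enolize the ring-opened α-aryloxy aldehyde (loss of configuration at C8' or β-elimination of silanolate), or the magnesium lactolate may open too slowly.
Fallback (acylation then reduction, no free aldehyde under basic conditions): it sets out from lactone 7 and returns at 13. MeNHOMe·HCl and i-PrMgCl in THF at −20 °C open the lactone to the Weinreb amide, (2R)-3-[(tert-butyldiphenylsilyl)oxy]-2-[4-(1,3-dioxolan-2-yl)-2-hydroxyphenoxy]-N-methoxy-N-methylpropanamide F7. Grignard reagent 11 (3 equiv, the first spent on the phenol) adds at −20 → 0 °C; the chelated tetrahedral intermediate should persist until work-up and then release the ketone, (2R)-3-[(tert-butyldiphenylsilyl)oxy]-1-[3,5-dimethoxy-4-(tetrahydro-2H-pyran-2-yloxy)phenyl]-2-[4-(1,3-dioxolan-2-yl)-2-hydroxyphenoxy]propan-1-one F8. NaBH4 in MeOH at −20 °C reduces F8 to 13 as the epimer mixture.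

Further compounds
F1 | step 8 | tert-butyl(4-bromo-2,6-dimethoxyphenoxy)dimethylsilane | COc1cc(Br)cc(OC)c1O[Si](C)(C)C(C)(C)C
F2 | step 8 | [4-[(tert-butyldimethylsilyl)oxy]-3,5-dimethoxyphenyl]magnesium bromide | COc1cc([Mg]Br)cc(OC)c1O[Si](C)(C)C(C)(C)C
F3 | step 8 | (1RS,2R)-1-[4-[(tert-butyldimethylsilyl)oxy]-3,5-dimethoxyphenyl]-3-[(tert-butyldiphenylsilyl)oxy]-2-[4-(1,3-dioxolan-2-yl)-2-hydroxyphenoxy]propan-1-ol | COc1cc(C(O)[C@@H](CO[Si](c2ccccc2)(c2ccccc2)C(C)(C)C)Oc2ccc(C3OCCO3)cc2O)cc(OC)c1O[Si](C)(C)C(C)(C)C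
F4 | step 8 | diacetate of F3 (acetates on the C7' oxygen and on the ring B phenol), (1RS,2R) | COc1cc(C(OC(C)=O)[C@@H](CO[Si](c2ccccc2)(c2ccccc2)C(C)(C)C)Oc2ccc(C3OCCO3)cc2OC(C)=O)cc(OC)c1O[Si](C)(C)C(C)(C)C
F5 | step 8 | 4-[(2R,3R)-2-[[(tert-butyldiphenylsilyl)oxy]methyl]-6-(1,3-dioxolan-2-yl)-2,3-dihydro-1,4-benzodioxin-3-yl]-2,6-dimethoxyphenol | COc1cc([C@H]2Oc3cc(C4OCCO4)ccc3O[C@@H]2CO[Si](c2ccccc2)(c2ccccc2)C(C)(C)C)cc(OC)c1O
F6 | step 3 | methyl (2S)-3-[(tert-butyldiphenylsilyl)oxy]-2-[(trifluoromethanesulfonyl)oxy]propanoate | COC(=O)[C@@H](OS(=O)(=O)C(F)(F)F)CO[Si](c1ccccc1)(c1ccccc1)C(C)(C)C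
F7 | step 7 | (2R)-3-[(tert-butyldiphenylsilyl)oxy]-2-[4-(1,3-dioxolan-2-yl)-2-hydroxyphenoxy]-N-methoxy-N-methylpropanamide | CON(C)C(=O)[C@H](Oc1ccc(C2OCCO2)cc1O)CO[Si](c1ccccc1)(c1ccccc1)C(C)(C)C
F8 | step 7 | (2R)-3-[(tert-butyldiphenylsilyl)oxy]-1-[3,5-dimethoxy-4-(tetrahydro-2H-pyran-2-yloxy)phenyl]-2-[4-(1,3-dioxolan-2-yl)-2-hydroxyphenoxy]propan-1-one | COc1cc(C(=O)[C@H](Oc2ccc(C3OCCO3)cc2O)CO[Si](c2ccccc2)(c2ccccc2)C(C)(C)C)cc(OC)c1OC1CCCCO1
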